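Read as percentages, the earlier runs looked impossible. By 120 min the autumn run had lost 70.6% of its J and the winter run 33.2%, at the same D, while the dawn run, with twice the D of winter, had lost 52.6%.

| flask | J | D | remark | time |
|---|---|---|---|---|
| autumn | 0.67 M | 0.95 M | run made earlier |  |
| winter | 1.5 M | 0.95 M | run made earlier |  |
| dawn | 1 M | 1.9 M | run made earlier |  |
| flask | 1.0 M | 0.950 M |  | 2.5 h |

- autumn (time / min: J / %, G / %): 20.0: 87.8, 6.2; 40.0: 76.4, 15.7; 60.0: 63.2, 25.1; 80.0: 50.3, 33.0; 90.0: 44.0, 35.4; 120: 29.4, 46.4
- winter (time / min: J / %, G / %): 10.0: 97.5, 1.6; 15.0: 94.6, 1.0; 25.0: 92.8, 5.0; 40.0: 89.4, 6.3; 80.0: 78.1, 14.1; 120: 66.8, 22.9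
- dawn (time / min: J / %, G / %): 10.0: 95.9, 1.3; 20.0: 91.0, 5.2; 30.0: 87.0, 9.4; 60.0: 74.5, 17.8; 120: 47.4, 37.2

(readings scatter by 1 percentage point)

- solid, in amounts per volume of the solution: J
- at the start none of J is in solution
- what has only dissolved of J counts as not reacted
- the reaction counts as stopped when no species that holds the J changes by six tenths of a point or more over the second half of the time

- the state of affairs at 2.5 h: stopped, and by what, or still going (for what has run out or reacted, a solid counts together with what of it has only dissolved) (D has run out first / all of J has reacted / it is still moving / forward and back rates have come level)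
- part of the J that has turned into other species by 2.5 h (what has only dissolved does not count)
- the G standing at 2.5 h, as a percentage of the J charged

Then I turned the percentages into concentrations. The losses became 0.473 M, 0.498 M and 0.526 M, so the puzzle went. From winter to dawn D rose and J fell, yet the loss barely moved, so I took the solid's dissolving as the rate-limiting step. Winter gave 0.00415 M min⁻¹, which I carried as the feed rate, the J leaving the solid per minute while solid stands.

For 2.5 h in the flask, I reckoned by that rate that 62.2% of the J would leave the solid and 37.8% would stay as solid. Taking D one for one against that amount, I reckoned 0.328 M of D left, so I expected the flask still moving. At its last reading, winter's G was 69.0% of its lost J, and by that ratio I put the flask at 42.9% G. Dissolved J does not count as converted, so I put conv between that figure and 62.2%.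

The forecast said it is still moving, with conv 63.5%, above my ceiling, and G 43.5%, reading the rate as “zero order in both”.

The flask gave it is still moving, with conv 52.8% and G 39.4%.

    J ⇌ Q, rate k1*(cs1 - [Q]) while solid is left; crystals form when [Q] > cs1 (solubility = 0.340 M, k = 2.30 × 10⁻⁴ s⁻¹)
    Q + D → G (k = 0.00180 L mol⁻¹ s⁻¹)
    G ⇌ Z (K = 0.390, k = 3.10 × 10⁻⁴ s⁻¹)

In the flask at 2.5 h, 7.25% stood dissolved as Q and 13.4% as Z. The feed rate had promised 37.8% J, and the flask held 40.0%. Stopped at 1.5 h, the same flask should by that rate have held 62.7%, and it held 62.9%.

(All runs were generated by integration with constants of no real substance, noise included.)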